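## Retrosynthetic overview

1. The acetate on the cyclopentanone is traced back to the acetyl group of a 2-acetylcyclopentanone (β-diketone) by an oxidative 1,2-acyl C→O shift, a Baeyer–Villiger-type excision of the C-4/C-15 unit of the sesquiterpene.
2. The β-diketone comes from a cadinane 4,5-epoxy-3-ketone by a Lewis-acid 1,2-acyl shift that contracts ring A from six to five members (cadinane → oplopane skeleton).
3. The 8α-OH / 9β-angelate / 10(14)-methylidene array comes from C-9 allylic hydroxylation and selective esterification of an 8α-hydroxycadina-4,10(14)-dien-3-one.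
4. That cadinane comes from a cationic (type 2 carbonyl-ene) closure of ring B onto the isopropenyl group of a γ-alkylated (S)-carvone; the C5 side chain is added with a nitroalkene by a vinylogous Mukaiyama–Michael/Nef step.
5. Ring order: ring A (six-membered, from carvone), then ring B (ene cyclization), then ring A contracted to the cyclopentanone.

Convention: cadinane numbering is kept throughout (C-1/C-6 ring fusion, C-3 ketone, C-4/C-15 the carbons that end as the acetyl group, C-5 acetate carbon, C-7 iPr, C-8 OH, C-9 ester, C-10=C-14); β is the face of H-1, α the face of H-6.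

Assumption: (E)-3-methyl-1-nitrobut-1-ene is bought as a catalogue compound.

## Route

Step 1
Reactants: 1 (S)-(+)-carvone
Product: 2 (5R)-1-(tert-butyldimethylsilyloxy)-2-methyl-5-(prop-1-en-2-yl)cyclohexa-1,3-diene (linear TBS dienol ether)
Conditions: KOtBu (1.1 equiv), THF–DMPU, −78 → 0 °C; TBSCl (1.3 equiv), −78 °C → rt
Reagents that add atoms: tert-butyldimethylsilyl chloride (TBSCl), CC(C)(C)[Si](C)(C)Cl
Why: γ-Deprotonation under equilibrating alkoxide conditions gives the thermodynamic linear (extended) dienolate, which is O-silylated (thermodynamic dienolate formation/O-silylation); the stereocentre is not touched.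

Step 2
Reactants: 2 linear TBS dienol ether; 3 (E)-3-methyl-1-nitrobut-1-ene
Product: 5 (2S)-3-methyl-2-[(1R,6R)-3-methyl-4-oxo-6-(prop-1-en-2-yl)cyclohex-2-en-1-yl]butanal, via silyl nitronate 4 (not isolated)
Conditions: TiCl4 (1.1 equiv), CH2Cl2, −78 °C; then H2O–THF, 0 °C → rt
Reagents that add atoms: (E)-3-methyl-1-nitrobut-1-ene 3, CC(C)/C=C/[N+](=O)[O-]; water, O
Why: Vinylogous Mukaiyama–Michael addition in which the dienol ether reacts at its γ-carbon (C-6) on the face anti to the isopropenyl group (1,6-trans), an open antiperiplanar transition state with H-7 in the crowded sector between C-1 and C-5 sets C-7, and the nitronate is hydrolysed in the same flask (Nef reaction) to the aldehyde.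

Step 3
Reactants: 5 aldehyde
Product: 6 8α-hydroxycadina-4,10(14)-dien-3-one (trans-fused; 1β-H, 6α-H, 7α-isopropyl)
Conditions: Me2AlCl (2.5 equiv), CH2Cl2, −78 → −20 °C; 1 M HCl work-up
Reagents that add atoms: none
Why: Type 2 carbonyl-ene (Prins-type) cyclization in which the Me2AlCl-bound aldehyde attacks the isopropenyl terminus through a chair with iPr equatorial and C=O axial (needed to take an allylic methyl hydrogen), giving the axial 8α-OH and the 10(14)-methylidene.

Step 4
Reactants: 6 cadinadienone
Product: 7 4β,5β-epoxy-8α-hydroxycadin-10(14)-en-3-one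
Conditions: 30% H2O2 (3 equiv), NaOH (0.3 equiv), MeOH, 0 °C
Reagents that add atoms: hydrogen peroxide, OO
Why: Weitz–Scheffer nucleophilic epoxidation is specific for the enone and leaves the methylidene alone; axial attack of hydroperoxide on C-5 of the trans-fused enone should give the 4β,5β-epoxide, whose configuration is not carried into the target.

Step 5
Reactants: 7 epoxy ketone
Product: 8 4β,5β-epoxy-8α,9β-dihydroxycadin-10(14)-en-3-one
Conditions: SeO2 (0.3 equiv), t-BuOOH (3 equiv), CH2Cl2, rt
Reagents that add atoms: selenium dioxide, O=[Se]=O; tert-butyl hydroperoxide, CC(C)(C)OO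
Why: SeO2/t-BuOOH allylic hydroxylation (ene reaction, then [2,3]-sigmatropic shift) goes to the allylic CH2 (C-9) in preference to the CH (C-1) and delivers oxygen axially, anti to the 8α-OH, giving the trans-diaxial 8α,9β-diol.

Step 6
Reactants: 8 epoxy diol; 9 angelic acid [(Z)-2-methylbut-2-enoic acid]
Product: 11 9β-angeloyloxy-4β,5β-epoxy-8α-hydroxycadin-10(14)-en-3-one, via mixed anhydride 10 (not isolated)
Conditions: 9 (1.5 equiv), 2,4,6-trichlorobenzoyl chloride (1.5 equiv), Et3N (3 equiv), toluene, rt; then 8, 75 °C
Reagents that add atoms: angelic acid 9, C/C=C(/C)C(=O)O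
Why: Yamaguchi mixed-anhydride esterification (no angelate → tiglate isomerisation) acylates the less hindered allylic 9β-OH, because the 8α-OH is a neomenthol-type axial alcohol next to the iPr group and the trans-diaxial geometry blocks acyl migration.

Step 7
Reactants: 11 epoxy ketone angelate
Product: 12 9β-angeloyloxy-8α-hydroxy-3(4→5)-abeo-cadin-10(14)-ene-3,4-dione (trans-hydrindan-3-one with the C-4/C-15 acetyl on C-5; drawn as the chelated Z-enol)
Conditions: BF3·OEt2 (30 mol %), CH2Cl2, −40 → 0 °C
Reagents that add atoms: none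
Why: Lewis-acid rearrangement of an α,β-epoxy ketone in which BF3 opens the epoxide at C-5 (C-4 is deactivated by the carbonyl) with concerted 1,2-shift of the acyl carbon C-3 from C-4 to C-5, contracting ring A to the cyclopentanone and turning C-4/C-15 into the acetyl group; C-5 becomes the enolised carbon of a β-diketone, so no configuration has to be controlled here.

Step 8
Reactants: 12 β-diketone
Product: 14 target CNP0317011.1 [(1R,3aR,5S,6S,7S,7aR)-1-(acetyloxy)-6-hydroxy-4-methylidene-2-oxo-7-(propan-2-yl)octahydro-1H-inden-5-yl (2Z)-2-methylbut-2-enoate], via hydroxy diketone 13 (not isolated)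
Conditions: trans-3-phenyl-2-(phenylsulfonyl)oxaziridine (1.2 equiv), DBU (0.3 equiv), CH2Cl2, −20 °C → rt
Reagents that add atoms: 3-phenyl-2-(phenylsulfonyl)oxaziridine (Davis reagent), O=S(=O)(N1OC1c1ccccc1)c1ccccc1
Why: Proposed new method: the amine-base enolate of the β-diketone is hydroxylated at C-5 by the oxaziridine, the tertiary alkoxide adds to the exocyclic acetyl carbonyl (oxiranolate) and C-5–C-4 cleavage gives the enolate of the α-acetoxy ketone (a formal Baeyer–Villiger excision), with C-5 set by protonation/equilibration to the pseudo-equatorial 5α-acetate (H-5 anti to H-6); the closest known reaction types are oxaziridine α-hydroxylation of 1,3-dicarbonyls and the base-catalysed α-hydroxy-β-diketone → α-ketol ester rearrangement.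

## Compound list

1 | (S)-(+)-carvone | CC1=CC[C@@H](CC1=O)C(C)=C | starting material
2 | (5R)-1-(tert-butyldimethylsilyloxy)-2-methyl-5-(prop-1-en-2-yl)cyclohexa-1,3-diene | CC1=C(O[Si](C)(C)C(C)(C)C)C[C@H](C=C1)C(C)=C | intermediate
3 | (E)-3-methyl-1-nitrobut-1-ene | CC(C)/C=C/[N+](=O)[O-] | starting material
4 | silyl nitronate of the Michael adduct (C=N geometry not defined) | C=C(C)[C@@H]1CC(=O)C(C)=C[C@H]1[C@H](C(C)C)C=[N+]([O-])O[Si](C)(C)C(C)(C)C | intermediate (not isolated)
5 | (2S)-3-methyl-2-[(1R,6R)-3-methyl-4-oxo-6-(prop-1-en-2-yl)cyclohex-2-en-1-yl]butanal | C=C(C)[C@@H]1CC(=O)C(C)=C[C@H]1[C@H](C(C)C)C=O | intermediate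
6 | 8α-hydroxycadina-4,10(14)-dien-3-one | C=C1[C@@H]2CC(=O)C(C)=C[C@H]2[C@H](C(C)C)[C@H](O)C1 | intermediate
7 | 4β,5β-epoxy-8α-hydroxycadin-10(14)-en-3-one | C=C1[C@@H]2CC(=O)[C@@]3(C)O[C@H]3[C@H]2[C@H](C(C)C)[C@H](O)C1 | intermediate
8 | 4β,5β-epoxy-8α,9β-dihydroxycadin-10(14)-en-3-one | C=C1[C@@H]2CC(=O)[C@@]3(C)O[C@H]3[C@H]2[C@H](C(C)C)[C@H](O)[C@H]1O | intermediate
9 | angelic acid | C/C=C(/C)C(=O)O | starting material
10 | angelic 2,4,6-trichlorobenzoic anhydride | C/C=C(/C)C(=O)OC(=O)c1c(Cl)cc(Cl)cc1Cl | intermediate (not isolated)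
11 | 9β-angeloyloxy-4β,5β-epoxy-8α-hydroxycadin-10(14)-en-3-one | C=C1[C@@H]2CC(=O)[C@@]3(C)O[C@H]3[C@H]2[C@H](C(C)C)[C@H](O)[C@H]1OC(=O)/C(C)=C\C | intermediate
12 | 9β-angeloyloxy-8α-hydroxy-3(4→5)-abeo-cadin-10(14)-ene-3,4-dione (chelated Z-enol) | C=C1[C@@H]2CC(=O)/C(=C(/C)O)[C@H]2[C@H](C(C)C)[C@H](O)[C@H]1OC(=O)/C(C)=C\C | intermediate
13 | 5-hydroxy derivative of 12 in the diketo form (C-5 not defined; erased in the next event) | C=C1[C@@H]2CC(=O)C(O)(C(C)=O)[C@H]2[C@H](C(C)C)[C@H](O)[C@H]1OC(=O)/C(C)=C\C | intermediate (not isolated)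
14 | CNP0317011.1, (1R,3aR,5S,6S,7S,7aR)-1-(acetyloxy)-6-hydroxy-4-methylidene-2-oxo-7-(propan-2-yl)octahydro-1H-inden-5-yl (2Z)-2-methylbut-2-enoate | C=C1[C@@H]2CC(=O)[C@H](OC(C)=O)[C@H]2[C@H](C(C)C)[C@H](O)[C@H]1OC(=O)/C(C)=C\C | target

## Step count and risks

Total steps: 8. Longest linear sequence: 8 (from 1; compounds 3 and 9 are bought).

**Step 8 (most likely to fail).** The tertiary alkoxide of 13 can also add to the ring carbonyl, which would give a ring-expanded δ-lactone instead of the acetate. Crude thermochemistry (cyclopentanone plus open-chain ester against δ-lactone plus methyl ketone, and the more acidic cyclopentanone as the better enolate leaving group) favours the acetate only slightly, so a mixture is possible. Both products interconvert through 13 under the same base. Fallback: set out from 12 and bring the acetate in from outside. Deacylative (Regitz) diazo transfer with 4-acetamidobenzenesulfonyl azide and DBU (MeCN, 0 °C) removes the acetyl group and gives the α-diazo ketone F3. Rh2(OAc)4-catalysed O–H insertion into acetic acid (CH2Cl2, rt), followed by Et3N equilibration of C-5, comes back to the route at 14.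

**Step 7.** The acyl shift competes with fluorohydrin formation and hydride shift (diosphenol), and the Lewis acid may be held by the free OH, the ester and the β-diketone product. Fallback: set out from 11 and do the shift in two stages. MgBr2·OEt2 (Et2O, −20 °C) opens the epoxide at C-5 with inversion to the diequatorial bromohydrin F2 (5α-bromo-4β-hydroxy ketone), whose equatorial C-5–Br bond is antiperiplanar to the ring bond C-3–C-4. AgBF4 with 2,6-di-tert-butylpyridine (CH2Cl2, 0 °C) then triggers the semipinacol 1,2-acyl shift with loss of bromide and comes back to the route at 12.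

**Step 2.** Three things can go wrong: α- instead of γ-attack, a poor ratio at C-7 (the open transition-state model is the weakest stereochemical argument in the route), and incomplete in-flask Nef hydrolysis to an α-branched aldehyde. Fallback: set out from 1 (with 3) and use dienamine catalysis in place of the silyl dienol ether. A cinchona-derived primary amine (9-amino-9-deoxy-epi-quinine or its quinidine-derived pseudo-enantiomer, 20 mol %, with 2-fluorobenzoic acid, toluene, 40 °C) gives γ-addition under catalyst control to the nitroalkane F1. A separate buffered TiCl3/NH4OAc Nef reaction (aq. THF) comes back to the route at 5. A wrong C-7 epimer of 5 can also be re-equilibrated with DBU before step 3, since only the epimer with an equatorial iPr cyclizes readily.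

## Further compounds

F1 | step 2 | (4R,5R)-2-methyl-4-[(2S)-3-methyl-1-nitrobutan-2-yl]-5-(prop-1-en-2-yl)cyclohex-2-en-1-one | C=C(C)[C@@H]1CC(=O)C(C)=C[C@H]1[C@H](C(C)C)C[N+](=O)[O-]
F2 | step 7 | 9β-angeloyloxy-5α-bromo-4β,8α-dihydroxycadin-10(14)-en-3-one | C=C1[C@@H]2CC(=O)[C@@](C)(O)[C@H](Br)[C@H]2[C@H](C(C)C)[C@H](O)[C@H]1OC(=O)/C(C)=C\C
F3 | step 8 | 9β-angeloyloxy-5-diazo-8α-hydroxy-4,15-dinor-3(4→5)-abeo-cadin-10(14)-en-3-one | C=C1[C@@H]2CC(=O)C(=[N+]=[N-])[C@H]2[C@H](C(C)C)[C@H](O)[C@H]1OC(=O)/C(C)=C\C
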